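**Plan**

1. Retrosynthesis: the C7=C8 alkene with its C6 methylene neighbour is read as the trace of an allyl sulfone. Cutting C9–C10 (ring B) and C4–C5 (ring A) in one radical cascade, with PhSO2 put back on C7 and the C3 hydroxyl closed to a C3–C4 oxirane, gives an open-chain (E,E)-2,15-diacetoxy-3,4-epoxy-7-sulfonyl diene.
2. Cutting C6–C7 (sulfone alkylation) gives a C10 allyl sulfone from (S)-citronellol and a C10 epoxy allylic bromide; the bromide is cut at C1–C2 (vinylogous aldol) into ethyl 3-methylbut-2-enoate and prenal.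
3. Forward: the two C10 halves are made separately and joined at C6–C7, both acetates are put on the open chain, and ring A and then ring B close in the last step while the sulfone leaves as a radical.
4. Enabling feature: C4, C5=C10 and C9=C8 sit in an epoxide–alkene–alkene array along the chain, and ring B holds a carbon (C7) allylic to C8 that can carry a radical leaving group, so the C8 radical can only end as the C7=C8 bond.
5. Stereochemistry: C13 is bought ((S)-citronellol); C2 is set by a catalytic enantioselective vinylogous aldol; C3 is relayed from C2 (threo hydroxyl-directed epoxidation); C5, C10 and C9 are relayed from C2/C3 in the cascade by chair–chair folding.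

Key step: step 14

Remark: locants C1–C20 follow labdane numbering of the target (C1–C10 decalin, C11–C16 side chain, C17 on C8, C18/C19 on C4, C20 on C10) and are used for the open-chain precursors as well; the target is (2S,3S,5S,9R,10S,13S).
Assumption: in step 6 the (S,S)-bisphosphoramide is taken to direct the dienolate to the Si face of prenal; should the facial sense be the reverse, the (R,R)-catalyst is used with nothing else changed.

**Route**

Step 1
Reactants: 1 (S)-citronellol
Product: 2 TBS ether of (S)-citronellol
Conditions: TBSCl, imidazole, DMF, 0 °C to rt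
Reagents that add atoms: tert-butyldimethylsilyl chloride, CC(C)(C)[Si](C)(C)Cl
Why: Standard imidazole-promoted silylation of a primary alcohol; the C13 stereocentre is untouched.

Step 2
Reactants: 2 TBS ether of (S)-citronellol
Product: 3 (2E,6S)-8-[(tert-butyldimethylsilyl)oxy]-2,6-dimethyloct-2-en-1-ol
Conditions: SeO2 (0.2 equiv), t-BuOOH, salicylic acid (cat.), CH2Cl2, rt
Reagents that add atoms: tert-butyl hydroperoxide, CC(C)(C)OO (terminal oxygen source); selenium dioxide, O=[Se]=O (oxygen carrier)
Why: Catalytic SeO2 allylic oxidation (ene reaction, then [2,3]-sigmatropic shift) hydroxylates the (E)-methyl group of a prenyl terminus selectively, which fixes the (E)-alkene that becomes C8=C9.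

Step 3
Reactants: 3 (E)-allylic alcohol
Product: 4 {[(3S,6E)-8-bromo-3,7-dimethyloct-6-en-1-yl]oxy}(tert-butyl)dimethylsilane
Conditions: CBr4, PPh3, CH2Cl2, 0 °C
Reagents that add atoms: carbon tetrabromide, BrC(Br)(Br)Br
Why: The Appel reaction converts the primary allylic alcohol into the bromide by SN2 displacement under neutral conditions that spare the silyl ether.

Step 4
Reactants: 4 allylic bromide
Product: 5 tert-butyl{[(3S,6E)-3,7-dimethyl-8-(phenylsulfonyl)oct-6-en-1-yl]oxy}dimethylsilane
Conditions: PhSO2Na, DMF, rt
Reagents that add atoms: sodium benzenesulfinate, [Na+].[O-]S(=O)c1ccccc1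
Why: The soft sulfinate sulfur displaces the primary allylic bromide (SN2 S-alkylation) to give the allyl sulfone with the alkene geometry kept.

Step 5
Reactants: 6 ethyl 3-methylbut-2-enoate
Product: 7 tert-butyl[(1-ethoxy-3-methylbuta-1,3-dien-1-yl)oxy]dimethylsilane
Conditions: LDA, THF, −78 °C; TBSCl, DMPU, −78 °C to rt
Reagents that add atoms: tert-butyldimethylsilyl chloride, CC(C)(C)[Si](C)(C)Cl
Why: Kinetic γ-deprotonation of the senecioate and O-silylation of the extended enolate give the vinylketene silyl acetal needed for a vinylogous Mukaiyama aldol reaction.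

Step 6
Reactants: 7 silyl dienol ether; 8 3-methylbut-2-enal (prenal)
Product: 9 ethyl (2E,5S)-5-hydroxy-3,7-dimethylocta-2,6-dienoate
Conditions: SiCl4 (1.1 equiv), (S,S)-bisphosphoramide C51H52N6O2P2 (5 mol %; two cyclic phosphoramide units built on (S)-N,N'-dimethyl-1,1'-binaphthyl-2,2'-diamine and joined by N,N'-dimethylpentane-1,5-diamine), i-Pr2NEt (10 mol %), CH2Cl2, −78 °C; then aq. NaHCO3
Reagents that add atoms: none
Why: In this Lewis-base-activated SiCl4 vinylogous Mukaiyama aldol addition the chiral phosphoramide-bound silicon cation activates prenal and the dienolate attacks through its γ-carbon in an open transition state to give the (E)-enoate; Si-face attack under catalyst control sets the (S)-carbinol that becomes C2.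

Step 7
Reactants: 9 (S)-hydroxy dienoate
Product: 10 ethyl (2E,5S)-5-[(2R)-3,3-dimethyloxiran-2-yl]-5-hydroxy-3-methylpent-2-enoate
Conditions: mCPBA, NaHCO3, CH2Cl2, 0 °C
Reagents that add atoms: 3-chloroperoxybenzoic acid, OOC(=O)c1cccc(Cl)c1
Why: In this hydroxyl-directed peracid epoxidation (Henbest effect) A1,3 strain from the (Z)-methyl group holds the carbinol C–H in the alkene plane, so hydrogen-bonded delivery syn to the hydroxyl gives the threo epoxy alcohol (C3), while the electron-poor enoate is inert.

Step 8
Reactants: 10 threo epoxy alcohol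
Product: 11 ethyl (2E,5S)-5-[(2R)-3,3-dimethyloxiran-2-yl]-3-methyl-5-[(triethylsilyl)oxy]pent-2-enoate
Conditions: TESCl, imidazole, DMAP (cat.), CH2Cl2, 0 °C
Reagents that add atoms: chlorotriethylsilane, CC[Si](Cl)(CC)CC
Why: Silylation under mild base keeps the acid-sensitive oxirane intact and masks the hydroxyl for the hydride and carbanion steps.

Step 9
Reactants: 11 epoxy TES ether ester
Product: 12 (2E,5S)-5-[(2R)-3,3-dimethyloxiran-2-yl]-3-methyl-5-[(triethylsilyl)oxy]pent-2-en-1-ol
Conditions: i-Bu2AlH (DIBAL-H, 2.3 equiv), CH2Cl2, −78 °C; aq. potassium sodium tartrate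
Reagents that add atoms: none
Why: DIBAL-H reduces the unsaturated ester in 1,2-fashion to the (E)-allylic alcohol at low temperature, where the trisubstituted oxirane and the silyl ether are not attacked.

Step 10
Reactants: 12 epoxy allylic alcohol
Product: 14 {[(1S,3E)-5-bromo-1-[(2R)-3,3-dimethyloxiran-2-yl]-3-methylpent-3-en-1-yl]oxy}triethylsilane, via allylic mesylate 13 (not isolated)
Conditions: MsCl, Et3N, THF, −40 °C; then LiBr, THF, −40 to 0 °C
Reagents that add atoms: lithium bromide, [Li+].[Br-]
Why: Mesylation and in situ SN2 displacement by bromide is the standard acid-free way to epoxy allylic bromides, so the oxirane survives.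

Step 11
Reactants: 5 allyl sulfone; 14 epoxy allylic bromide
Product: 15 coupled C20 epoxy sulfone bis-silyl ether (C7 epimers)
Conditions: n-BuLi, THF, −78 °C; then 14, −78 to −40 °C
Reagents that add atoms: none
Why: Alkylation of the sulfone-stabilised allyl anion (Julia-type prenyl coupling) takes place at the α-carbon, forming the C6–C7 bond and leaving the sulfone on C7 as an epimer mixture that is of no consequence.

Step 12
Reactants: 15 coupled bis-silyl ether
Product: 16 (3S,6E,10E,13S)-13-[(2R)-3,3-dimethyloxiran-2-yl]-3,7,11-trimethyl-8-(phenylsulfonyl)trideca-6,10-diene-1,13-diol (C8 epimers; C8 of this name is C7 in labdane numbering)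
Conditions: Bu4NF, AcOH (1:1), THF, 0 °C to rt
Reagents that add atoms: none
Why: Buffered fluoride cleaves both silyl ethers, and the buffering should avoid base-induced loss of sulfinate and opening or migration of the oxirane.

Step 13
Reactants: 16 epoxy sulfone diol
Product: 17 1,13-diacetate of 16 (cyclization precursor)
Conditions: Ac2O, pyridine, DMAP (cat.), CH2Cl2, 0 °C to rt
Reagents that add atoms: acetic anhydride, CC(=O)OC(C)=O
Why: DMAP-catalysed acylation puts the two acetates of the target on O2 and O15 while the future C3 hydroxyl is still locked in the oxirane, so no selective acetylation is ever required.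

Step 14
Reactants: 17 epoxy sulfone diacetate
Product: 19 target (2S,3S,5S,9R,10S,13S)-2,15-diacetoxylabd-7-en-3-ol, via 3-O-trimethylsilyl ether 18 (not isolated)
Conditions: Cp2TiCl2 (0.3 equiv), Mn dust, Me3SiCl, 2,4,6-collidine, THF (dilute, slow addition of 17), rt; then 1 M aq. HCl, THF, 0 °C
Reagents that add atoms: none
Why: Proposed new method: Cp2TiCl (trivalent titanium, regenerated from Cp2TiCl2 by Mn with Me3SiCl/collidine) opens the oxirane homolytically at the tertiary carbon to give the C4 radical with the C3–O bond and its configuration intact; this radical closes ring A by 6-endo-trig addition to C5, the tertiary C10 radical so formed closes ring B by 6-endo-trig addition to C9, and the resulting tertiary C8 radical loses the β-sulfonyl group from C7 as PhSO2• (reduced to sulfinate by the metal), which places the alkene at C7=C8 and nowhere else. The closest known reaction types are the titanocene-catalysed epoxypolyprene bicyclization to labdanes, which ends by titanium trapping and β-hydride loss to the exocyclic alkene, and radical SH2' cyclizations onto allyl sulfones that end by β-scission of a sulfonyl radical; their union in one cascade is the untested part, and it is plausible because the fragmentation is unimolecular whereas the competing trapping by titanium is bimolecular and would in any case end in β-elimination of sulfinate to the same alkene. C5, C10 and C9 are set by substrate control in a chair–chair folding of the (E,E)-triene in which the C3 titanoxy and C2 acetoxy groups are both equatorial (the threo array makes the two preferences reinforce each other), giving the trans-decalin with axial C20 methyl and equatorial C9 side chain in the enantiomeric series dictated by the (3R)-oxirane, while C2, C3 and C13 pass through unchanged. The step needs tertiary rather than secondary epoxide opening (radical stability), 6-endo rather than 5-exo closures (trisubstituted alkenes attacked at their CH ends) and a C7=C8 rather than an exocyclic or C8=C9 alkene (the C7 sulfone); both C7 epimers of 17 converge because C7 becomes sp2. Me3SiCl caps the titanium alkoxide as silyl ether 18, which blocks acetyl migration from O2 to O3, and dilute HCl then frees the C3 hydroxyl without touching the acetates.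

**Compound list**

1 | (S)-citronellol, (3S)-3,7-dimethyloct-6-en-1-ol | CC(C)=CCC[C@H](C)CCO | starting material
2 | tert-butyl{[(3S)-3,7-dimethyloct-6-en-1-yl]oxy}dimethylsilane | CC(C)=CCC[C@H](C)CCO[Si](C)(C)C(C)(C)C | intermediate
3 | (2E,6S)-8-[(tert-butyldimethylsilyl)oxy]-2,6-dimethyloct-2-en-1-ol | OC/C(C)=C/CC[C@H](C)CCO[Si](C)(C)C(C)(C)C | intermediate
4 | {[(3S,6E)-8-bromo-3,7-dimethyloct-6-en-1-yl]oxy}(tert-butyl)dimethylsilane | BrC/C(C)=C/CC[C@H](C)CCO[Si](C)(C)C(C)(C)C | intermediate
5 | tert-butyl{[(3S,6E)-3,7-dimethyl-8-(phenylsulfonyl)oct-6-en-1-yl]oxy}dimethylsilane | O=S(=O)(C/C(C)=C/CC[C@H](C)CCO[Si](C)(C)C(C)(C)C)c1ccccc1 | intermediate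
6 | ethyl 3-methylbut-2-enoate | CCOC(=O)C=C(C)C | starting material
7 | tert-butyl[(1-ethoxy-3-methylbuta-1,3-dien-1-yl)oxy]dimethylsilane | CCOC(=CC(C)=C)O[Si](C)(C)C(C)(C)C | intermediate
8 | 3-methylbut-2-enal (prenal) | CC(C)=CC=O | starting material
9 | ethyl (2E,5S)-5-hydroxy-3,7-dimethylocta-2,6-dienoate | CC(C)=C[C@@H](O)C/C(C)=C/C(=O)OCC | intermediate
10 | ethyl (2E,5S)-5-[(2R)-3,3-dimethyloxiran-2-yl]-5-hydroxy-3-methylpent-2-enoate (threo) | CC1(C)O[C@@H]1[C@@H](O)C/C(C)=C/C(=O)OCC | intermediate
11 | ethyl (2E,5S)-5-[(2R)-3,3-dimethyloxiran-2-yl]-3-methyl-5-[(triethylsilyl)oxy]pent-2-enoate | CC1(C)O[C@@H]1[C@@H](O[Si](CC)(CC)CC)C/C(C)=C/C(=O)OCC | intermediate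
12 | (2E,5S)-5-[(2R)-3,3-dimethyloxiran-2-yl]-3-methyl-5-[(triethylsilyl)oxy]pent-2-en-1-ol | CC1(C)O[C@@H]1[C@@H](O[Si](CC)(CC)CC)C/C(C)=C/CO | intermediate
13 | methanesulfonate of 12 (not isolated) | CC1(C)O[C@@H]1[C@@H](O[Si](CC)(CC)CC)C/C(C)=C/COS(C)(=O)=O | intermediate
14 | {[(1S,3E)-5-bromo-1-[(2R)-3,3-dimethyloxiran-2-yl]-3-methylpent-3-en-1-yl]oxy}triethylsilane | CC1(C)O[C@@H]1[C@@H](O[Si](CC)(CC)CC)C/C(C)=C/CBr | intermediate
15 | tert-butyl{[(3S,6E,10E,13S)-13-[(2R)-3,3-dimethyloxiran-2-yl]-3,7,11-trimethyl-8-(phenylsulfonyl)-13-[(triethylsilyl)oxy]trideca-6,10-dien-1-yl]oxy}dimethylsilane, C8 epimers | CC1(C)O[C@@H]1[C@@H](O[Si](CC)(CC)CC)C/C(C)=C/CC(S(=O)(=O)c1ccccc1)/C(C)=C/CC[C@H](C)CCO[Si](C)(C)C(C)(C)C | intermediate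
16 | (3S,6E,10E,13S)-13-[(2R)-3,3-dimethyloxiran-2-yl]-3,7,11-trimethyl-8-(phenylsulfonyl)trideca-6,10-diene-1,13-diol, C8 epimers | CC1(C)O[C@@H]1[C@@H](O)C/C(C)=C/CC(S(=O)(=O)c1ccccc1)/C(C)=C/CC[C@H](C)CCO | intermediate
17 | (3S,6E,10E,13S)-13-[(2R)-3,3-dimethyloxiran-2-yl]-3,7,11-trimethyl-8-(phenylsulfonyl)trideca-6,10-diene-1,13-diyl diacetate, C8 epimers | CC1(C)O[C@@H]1[C@@H](OC(C)=O)C/C(C)=C/CC(S(=O)(=O)c1ccccc1)/C(C)=C/CC[C@H](C)CCOC(C)=O | intermediate
18 | 3-O-trimethylsilyl ether of the target (not isolated) | CC(=O)OCC[C@@H](C)CC[C@@H]1C(C)=CC[C@@H]2C(C)(C)[C@H](O[Si](C)(C)C)[C@@H](OC(C)=O)C[C@@]12C | intermediate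
19 | CNP0144124.2, (2S,3S,5S,9R,10S,13S)-2,15-diacetoxylabd-7-en-3-ol (trans-decalin; 2-OAc and 3-OH trans-diequatorial) | CC(=O)OCC[C@@H](C)CC[C@@H]1C(C)=CC[C@@H]2C(C)(C)[C@H](O)[C@@H](OC(C)=O)C[C@@]12C | target

**Count and risks**

Total steps: 14. Longest linear sequence: 10 steps (steps 5–14, from ethyl 3-methylbut-2-enoate); the citronellol branch is 8 steps (steps 1–4 and 11–14).

Steps most likely to fail:

Step 14 (proposed new method). What may go wrong: the C4 or C10 radical is reduced or trapped by titanium before ring closure, the sulfonyl radical adds back and scrambles the allyl sulfone before the cascade starts, or the acetate migrates from O2 to O3 on the metal alkoxide. Fallback with known chemistry, setting out from 15: the sulfone is removed first by reductive desulfonylation (sodium amalgam, Na2HPO4, MeOH/THF, −20 °C) to give the sulfone-free bis-silyl epoxy diene F1. Bu4NF/AcOH then gives the epoxy diol F2, and Ac2O/pyridine gives the epoxy diacetate F3. The established titanocene cyclization of epoxypolyprenyl acetates (Cp2TiCl from Cp2TiCl2 and Mn dust, THF, aqueous work-up) should give the exocyclic alkene isomer F4 (C8=C17). A hydrogen-atom-transfer alkene isomerization with chloro[N,N'-bis(3,5-di-tert-butylsalicylidene)cyclohexane-1,2-diaminato]cobalt (trivalent cobalt, C36H52ClCoN2O2; PhSiH3 cat., benzene, rt) should then move the 1,1-disubstituted alkene into the ring at C7=C8, because the hydrogen on C7 is more accessible than the one on C9 beside the quaternary C10. This returns to 19.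

Step 6. What may go wrong: poor enantiofacial discrimination with the β,β-disubstituted enal, attack through the α- instead of the γ-carbon of the dienolate, or acid-promoted ionization of the sensitive allylic carbinol. Fallback, setting out from 7 and 8: an achiral Lewis acid (BF3·OEt2, CH2Cl2, −78 °C) gives the racemic hydroxy dienoate F5. Oxidation (Dess–Martin periodinane, NaHCO3, CH2Cl2) gives the dienone F6. Corey–Bakshi–Shibata reduction [(R)-1-methyl-3,3-diphenyltetrahydro-1H,3H-pyrrolo[1,2-c][1,3,2]oxazaborole, catecholborane, toluene, −78 °C] then sets the carbinol by reagent control at the ketone and returns to 9.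

Step 12. What may go wrong: base-induced 1,2-elimination of benzenesulfinate toward a conjugated triene, or alkoxide-triggered epoxide migration (Payne rearrangement) once the C2 hydroxyl is free. Fallback, setting out from 15, changes the order of events: 15 is submitted directly to the cascade of step 14 without the acidic work-up, giving the tris-silylated bicycle F7. Bu4NF (THF, rt) then removes all three silyl groups from a compound that no longer holds a sulfone or an epoxide, giving the triol F8. Ac2O/pyridine (2 equiv, 0 °C) should acetylate the primary C15 and the unhindered equatorial C2 hydroxyls before the neopentyl C3 hydroxyl, returning to 19.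

**Further compounds**

F1 | step 14 | tert-butyl{[(3S,6E,10E,13S)-13-[(2R)-3,3-dimethyloxiran-2-yl]-3,7,11-trimethyl-13-[(triethylsilyl)oxy]trideca-6,10-dien-1-yl]oxy}dimethylsilane | CC1(C)O[C@@H]1[C@@H](O[Si](CC)(CC)CC)C/C(C)=C/CC/C(C)=C/CC[C@H](C)CCO[Si](C)(C)C(C)(C)C
F2 | step 14 | (3S,6E,10E,13S)-13-[(2R)-3,3-dimethyloxiran-2-yl]-3,7,11-trimethyltrideca-6,10-diene-1,13-diol | CC1(C)O[C@@H]1[C@@H](O)C/C(C)=C/CC/C(C)=C/CC[C@H](C)CCO
F3 | step 14 | (3S,6E,10E,13S)-13-[(2R)-3,3-dimethyloxiran-2-yl]-3,7,11-trimethyltrideca-6,10-diene-1,13-diyl diacetate | CC1(C)O[C@@H]1[C@@H](OC(C)=O)C/C(C)=C/CC/C(C)=C/CC[C@H](C)CCOC(C)=O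
F4 | step 14 | (2S,3S,5S,9R,10S,13S)-2,15-diacetoxylabd-8(17)-en-3-ol (exocyclic alkene isomer of the target) | CC(=O)OCC[C@@H](C)CC[C@@H]1C(=C)CC[C@@H]2C(C)(C)[C@H](O)[C@@H](OC(C)=O)C[C@@]12C
F5 | step 6 | racemic ethyl (2E)-5-hydroxy-3,7-dimethylocta-2,6-dienoate | CC(C)=CC(O)C/C(C)=C/C(=O)OCC
F6 | step 6 | ethyl (2E)-3,7-dimethyl-5-oxoocta-2,6-dienoate | CC(C)=CC(=O)C/C(C)=C/C(=O)OCC
F7 | step 12 | 15-O-TBS, 2-O-TES, 3-O-TMS ether of (2S,3S,5S,9R,10S,13S)-labd-7-ene-2,3,15-triol | CC(C)(C)[Si](C)(C)OCC[C@@H](C)CC[C@@H]1C(C)=CC[C@@H]2C(C)(C)[C@H](O[Si](C)(C)C)[C@@H](O[Si](CC)(CC)CC)C[C@@]12C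
F8 | step 12 | (2S,3S,5S,9R,10S,13S)-labd-7-ene-2,3,15-triol | OCC[C@@H](C)CC[C@@H]1C(C)=CC[C@@H]2C(C)(C)[C@H](O)[C@@H](O)C[C@@]12C
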